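**Assumption:** Coloratanin A (5,7,4'-trihydroxy-6-prenyl-3'-(3-hydroxy-3-methylbutyl)isoflavone) has no stereocenters. The carbinol carbon carries two methyls, so the compound is achiral and no enantioselective step is needed.

## Retrosynthetic overview
1. Disconnect the C3–C1' bond (Suzuki–Miyaura) and the 7-O-MOM group. This gives 3-iodochromone **7** and aryl-Bpin **11**.
2. **11** comes from 4-bromophenol (**8**) by ortho-hydroarylation with 2-methylbut-3-en-2-ol (**9**, the proposed new step), followed by Miyaura borylation.
3. **7** comes from cross-metathesis of a 6-allyl group, which comes from Claisen rearrangement of a 5-O-allyl ether. The Claisen is regiospecific for C6 because C4a is blocked.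
4. The pyranone ring is closed by I2-mediated enaminone cyclization (Step 4), which also installs the C3 iodide. The 5-O-allyl chromone is made from desymmetrized phloroacetophenone, whose two chelated OH groups are equivalent.
5. Order of bond formation: pyranone ring, then C6–allyl (Claisen), then prenyl (CM), then the C3-aryl bond, then global deprotection.

## Route

**Step 1**
Reactants: **1** 2,4,6-trihydroxyacetophenone
Product: **2** 1-(2,6-dihydroxy-4-(methoxymethoxy)phenyl)ethan-1-one
Conditions: MOMCl (1.0 equiv), K2CO3 (1.1 equiv), acetone, 0 °C to rt, 12 h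
Reagents that add atoms: MOMCl, ClCOC
Why: The non-chelated, most acidic 4-OH is alkylated selectively over the two C=O-chelated OH groups (Williamson-type MOM protection).

**Step 2**
Reactants: **2**
Product: **3** 1-(2-(allyloxy)-6-hydroxy-4-(methoxymethoxy)phenyl)ethan-1-one
Conditions: allyl bromide (1.1 equiv), K2CO3 (1.2 equiv), acetone, reflux, 12 h
Reagents that add atoms: allyl bromide, BrCC=C
Why: The two chelated OH groups are homotopic, so mono-O-allylation gives one constitutional product (Williamson ether synthesis). The free OH is retained for ring closure, and the allyl ether marks the future 5-O position.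

**Step 3**
Reactants: **3**
Product: **4** (E)-3-(dimethylamino)-1-(2-(allyloxy)-6-hydroxy-4-(methoxymethoxy)phenyl)prop-2-en-1-one
Conditions: DMF-DMA (3 equiv), toluene, 100 °C, 4 h
Reagents that add atoms: DMF-DMA, CN(C)C(OC)OC
Why: The acetyl CH3 condenses with the amide acetal to give the enaminone (Bredereck-type condensation). The OMe and OMOM groups and the allyl ether are inert.

**Step 4**
Reactants: **4**
Product: **5** 5-(allyloxy)-3-iodo-7-(methoxymethoxy)-4H-chromen-4-one
Conditions: I2 (1.5 equiv), CHCl3, rt, 3 h; then aq. Na2S2O3
Reagents that add atoms: I2, II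
Why: I2 iodinates the enaminone α-carbon. The free phenol then adds to the β-carbon and HNMe2 is lost (Gammill-type 3-iodochromone synthesis). Only one OH is free, so the ring closes unambiguously to the 5-O-allyl, 7-OMOM chromone.

**Step 5**
Reactants: **5**
Product: **6** 6-allyl-5-hydroxy-3-iodo-7-(methoxymethoxy)-4H-chromen-4-one
Conditions: N,N-diethylaniline, 190 °C (microwave), 30 min
Reagents that add atoms: none (isomerization)
Why: Aromatic Claisen [3,3] rearrangement. The only free ortho position of the 5-O-allyl ether is C6, because C4a is substituted. The C5-OH is then re-chelated to C4=O.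

**Step 6**
Reactants: **6**
Product: **7** 5-hydroxy-3-iodo-7-(methoxymethoxy)-6-(3-methylbut-2-en-1-yl)-4H-chromen-4-one
Conditions: 2-methyl-2-butene (20 equiv), Hoveda–Grubbs II (5 mol %), CH2Cl2, 40 °C (sealed), 12 h
Reagents that add atoms: 2-methyl-2-butene, CC=C(C)C
Why: Cross-metathesis of the terminal allyl alkene with 2-methyl-2-butene gives the trisubstituted prenyl alkene. The vinyl iodide, the chelated phenol and the MOM ether are tolerated.

**Step 7 (new step)**
Reactants: **8** 4-bromophenol (2.0 equiv); **9** 2-methylbut-3-en-2-ol (1.0 equiv)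
Product: **10** 4-bromo-2-(3-hydroxy-3-methylbutyl)phenol
Conditions: Re2(CO)10 (5 mol %), mesitylene, 150 °C, sealed tube, 24 h
Reagents that add atoms: none
Why: Proposed new method: phenol-directed, Re(I)-catalyzed ortho C–H alkylation with an alkene that carries a free tertiary allylic alcohol, which has not been shown.
- The alcohol cannot isomerize to a carbonyl because it has no carbinol H.
- Mechanism: Re-phenoxide formation, ortho C–H metalation to a five-membered oxa-rhenacycle, then 1,2-insertion of the vinyl carbinol. Aryl migrates to the unhindered terminal CH2, placing Re on the internal carbon. Protonolysis by the next phenol O–H releases the linear (anti-Markovnikov) chain and regenerates Re-phenoxide.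
- The para-Br blocks para alkylation, and excess phenol limits bis-ortho alkylation.
- The closest known reaction is Re2(CO)10 ortho-alkylation of phenols with simple alkenes.

**Step 8**
Reactants: **10**
Product: **11** 2-(3-hydroxy-3-methylbutyl)-4-(4,4,5,5-tetramethyl-1,3,2-dioxaborolan-2-yl)phenol
Conditions: B2pin2 (1.2 equiv), Pd(dppf)Cl2·CH2Cl2 (3 mol %), KOAc (3 equiv), 1,4-dioxane, 90 °C, 8 h
Reagents that add atoms: B2pin2, CC1(C)OB(OC1(C)C)B1OC(C)(C)C(C)(C)O1
Why: Miyaura borylation of the aryl bromide. The free phenol and tertiary alcohol are tolerated under the mild base KOAc.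

**Step 9**
Reactants: **7** (1.0 equiv); **11** (1.3 equiv)
Product: **12** 3-(4-hydroxy-3-(3-hydroxy-3-methylbutyl)phenyl)-5-hydroxy-7-(methoxymethoxy)-6-(3-methylbut-2-en-1-yl)-4H-chromen-4-one
Conditions: Pd(PPh3)4 (5 mol %), Na2CO3 (3 equiv), DME/H2O 4:1, 80 °C, 4 h, Ar
Reagents that add atoms: none
Why: Suzuki–Miyaura coupling at the reactive vinyl C–I bond. The 5-OH is chelated and untouched, carbonate is mild enough not to open the chromone, and the prenyl alkene survives.

**Step 10**
Reactants: **12**
Product: **13** Coloratanin A
Conditions: 3 M HCl (aq.), THF/MeOH 1:1, 40 °C, 3 h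
Reagents that add atoms: none (MOM is removed as CH2O and MeOH)
Why: Acid hydrolysis of the aryl MOM acetal. Mild, short conditions avoid chroman formation from the prenyl phenol and the tertiary alcohol. No stereocenters exist to be scrambled.

## Final checks
- **Target match.** Product **13** has a chromone core with 2-H, 3-aryl, 4-C=O, 5-OH, 6-prenyl, 7-OH and 8-H. The B ring is 4'-OH with 3'-CH2CH2C(CH3)2OH, matching the target SMILES.
- **Atom accounting.** Each step's product follows from its reactants and listed reagents. Step 5 is an isomerization, and step 10 only removes the MOM group.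
- **Group compatibility.** The prenyl alkene is made after the thermal step (Step 5) and is untouched by Steps 8–10. The free OH groups and the tertiary alcohol are inert in Steps 8 and 9.

## Compound list
1 | 2,4,6-trihydroxyacetophenone | CC(=O)c1c(O)cc(O)cc1O | starting material
2 | 2',6'-dihydroxy-4'-(MOM-oxy)acetophenone | CC(=O)c1c(O)cc(OCOC)cc1O | intermediate
3 | 2'-allyloxy-6'-hydroxy-4'-(MOM-oxy)acetophenone | CC(=O)c1c(O)cc(OCOC)cc1OCC=C | intermediate
4 | (E)-enaminone of 3 | CN(C)/C=C/C(=O)c1c(O)cc(OCOC)cc1OCC=C | intermediate
5 | 5-allyloxy-3-iodo-7-MOM-oxychromone | O=c1c(I)coc2cc(OCOC)cc(OCC=C)c12 | intermediate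
6 | 6-allyl-5-hydroxy-3-iodo-7-MOM-oxychromone | C=CCc1c(OCOC)cc2occ(I)c(=O)c2c1O | intermediate
7 | 5-hydroxy-3-iodo-7-MOM-oxy-6-prenylchromone | CC(C)=CCc1c(OCOC)cc2occ(I)c(=O)c2c1O | intermediate
8 | 4-bromophenol | Oc1ccc(Br)cc1 | starting material
9 | 2-methylbut-3-en-2-ol | C=CC(C)(C)O | starting material
10 | 4-bromo-2-(3-hydroxy-3-methylbutyl)phenol | CC(C)(O)CCc1cc(Br)ccc1O | intermediate
11 | aryl pinacol boronate | CC(C)(O)CCc1cc(B2OC(C)(C)C(C)(C)O2)ccc1O | intermediate
12 | MOM-protected isoflavone | CC(C)=CCc1c(OCOC)cc2occ(-c3ccc(O)c(CCC(C)(C)O)c3)c(=O)c2c1O | intermediate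
13 | Coloratanin A (achiral) | CC(C)=CCc1c(O)cc2occ(-c3ccc(O)c(CCC(C)(C)O)c3)c(=O)c2c1O | target

## Totals
Total steps: 10. Longest linear sequence: 8 (Steps 1–6, 9, 10). The B-ring branch (Steps 7, 8) is 2 steps.

## Three steps most likely to fail
1. **Step 7 (proposed new hydroarylation).** Risks are low conversion, β-OH elimination to the ortho-prenyl phenol, and dehydrative cyclization to a 2,2-dimethylchroman.
   - Fallback (known chemistry): use commercial 6-bromo-3,4-dihydrocoumarin and add excess MeMgBr (THF, 0 °C). This opens the lactone and adds twice to give **10**.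
2. **Step 5 (thermal Claisen in the presence of the C–I bond).** Risks are deiodination and decomposition at 190 °C.
   - Fallback: replace Steps 2, 5 and 6 with a 5-O-(1,1-dimethylallyl) ether. Make the 1,1-dimethylpropargyl ether with CuCl/DBU and 3-chloro-3-methylbutyne, then partially reduce it with Lindlar catalyst. Its low-temperature Claisen gives the normal prenyl group at C6 directly.
3. **Step 10 (acidic MOM removal).** Risk is acid-mediated cyclization of the prenyl phenol or the tertiary alcohol to chromans.
   - Fallback: use a 7-O-TBS group in place of MOM (TBSCl/imidazole in Step 1) and remove it at the end with TBAF/AcOH, which avoids acid.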